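**Retrosynthetic overview**
- The aldehyde comes last, by allylic oxidation of the isopropenyl group; the tiglate comes from the (R)-carbinol and tigloyl chloride; the carbinol comes from the aryl methyl ketone by asymmetric transfer hydrogenation.
- The trans-3-acetoxy-2-isopropenyl-2,3-dihydrobenzofuran comes from a 2,2-dimethyl-2H-chromene by an enantioselective acetoxylative ring contraction, in which the ring oxygen shifts from C2 to C3 (pyran to dihydrofuran). This step sets both ring stereocenters.
- The 6-acetylchromene comes from 6-bromochromene and a Weinreb amide; the bromochromene comes from 4-bromophenol and 3-methylbut-2-enal.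
- Ring order: benzene ring bought, pyran ring formed in step 1, pyran contracted to the dihydrofuran in step 3.

Assumption: the SMILES is read as the (E)-2-methylbut-2-enoate (tiglate), with 2S,3R (trans) on the dihydrobenzofuran and R at the carbinol carbon.
Assumption: the (R,R)-lactate-derived diacetoxyiodoarene (a known reagent, made from 2-iodoresorcinol and methyl (S)-lactate, then oxidised in AcOH) is taken to attack the 3-Si,4-Re face of 9; if the sense proves opposite, its (S,S)-enantiomer is used and nothing else changes.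

**Step 1**
Reactants: 1 4-bromophenol; 2 3-methylbut-2-enal
Product: 5 6-bromo-2,2-dimethyl-2H-chromene, via benzodioxaborinine 3 (not isolated), via ortho-quinone methide 4 (not isolated)
Conditions: PhB(OH)2 (1.0 equiv), EtCO2H (0.3 equiv), toluene, reflux, Dean–Stark, 24 h
Reagents that add atoms: none
Why: Boron-templated ortho-addition of the phenol to the enal gives benzodioxaborinine 3, which expels PhBO to give ortho-quinone methide 4 that closes by oxa-6π electrocyclization (chromene annulation of a phenol with an enal); no stereocenter is formed.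

**Step 2**
Reactants: 5 6-bromo-2,2-dimethyl-2H-chromene; 6 N-methoxy-N-methylacetamide
Product: 9 1-(2,2-dimethyl-2H-chromen-6-yl)ethan-1-one, via aryllithium 7 (not isolated), via lithium hemiaminal 8 (not isolated)
Conditions: n-BuLi (1.05 equiv), THF, −78 °C, 30 min; then 6 (1.2 equiv), −78 → 0 °C; aq. NH4Cl
Reagents that add atoms: none
Why: Fast bromine–lithium exchange gives aryllithium 7, and the Weinreb amide stops at the chelated tetrahedral adduct 8, so only the methyl ketone is released on work-up (Weinreb ketone synthesis); no stereocenter is formed.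

**Step 3**
Reactants: 9 1-(2,2-dimethyl-2H-chromen-6-yl)ethan-1-one
Product: 11 (2S,3R)-5-acetyl-2-(prop-1-en-2-yl)-2,3-dihydro-1-benzofuran-3-yl acetate, via iodane adduct 10 (not isolated)
Conditions: (R,R)-ArI(OAc)2 (1.1 equiv; Ar = 2,6-bis[(R)-1-(methoxycarbonyl)ethoxy]phenyl), BF3·OEt2 (1.5 equiv), CH2Cl2, −78 → −40 °C, 3 h; Et3N then aq. NaHCO3 at −40 °C
Reagents that add atoms: dimethyl (2R,2'R)-2,2'-{[2-(diacetoxy-λ3-iodanyl)-1,3-phenylene]bis(oxy)}dipropanoate, COC(=O)[C@@H](C)Oc1cccc(O[C@H](C)C(=O)OC)c1I(OC(C)=O)OC(C)=O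
Why: Proposed new method: the BF3-activated chiral trivalent-iodine reagent adds to the styrene-type C3=C4 bond from one face and acetate attacks benzylic C4 anti to iodine, giving the trans-diequatorial adduct 10 whose C3–I bond is antiperiplanar to the C2–O1 bond, so the ring oxygen shifts from C2 to C3 with inversion as the iodoarene leaves and the resulting tertiary cation loses a methyl proton to the released acetate; this contracts the pyran to the trans-3-acetoxy-2-isopropenyl dihydrofuran, with 3R set by the anti acetate delivery and 2S by the inversion at the former C3, both governed by the facial choice of the reagent. The closest known reactions are the enantioselective vicinal diacetoxylation of styrenes with lactate-derived diacetoxyiodoarenes, the ring contraction of 1,2-dihydronaphthalenes to indanes mediated by trivalent iodine or trivalent thallium, and the solvolytic ring contraction of 2,2-dimethylchroman-3-yl sulfonates to 2-isopropenyl-2,3-dihydrobenzofurans; these have not been merged into one enantioselective acetoxylative ring contraction of a 2H-chromene.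

**Step 4**
Reactants: 11 (2S,3R)-5-acetyl-2-(prop-1-en-2-yl)-2,3-dihydro-1-benzofuran-3-yl acetate
Product: 12 (2S,3R)-5-[(1R)-1-hydroxyethyl]-2-(prop-1-en-2-yl)-2,3-dihydro-1-benzofuran-3-yl acetate
Conditions: RuCl(p-cymene)[(R,R)-TsDPEN] (1 mol%), HCO2H/Et3N (5:2), CH2Cl2, 28 °C, 24 h
Reagents that add atoms: none
Why: Noyori asymmetric transfer hydrogenation, in which the (R,R)-TsDPEN hydride complex of divalent ruthenium delivers hydride to the Si face of the aryl methyl ketone and gives the (R)-carbinol under catalyst control, while the acetate, the alkene and the ring stereocenters are untouched.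

**Step 5**
Reactants: 12 (2S,3R)-5-[(1R)-1-hydroxyethyl]-2-(prop-1-en-2-yl)-2,3-dihydro-1-benzofuran-3-yl acetate; 13 (2E)-2-methylbut-2-enoyl chloride
Product: 14 (1R)-1-[(2S,3R)-3-acetoxy-2-(prop-1-en-2-yl)-2,3-dihydro-1-benzofuran-5-yl]ethyl (2E)-2-methylbut-2-enoate
Conditions: pyridine (3 equiv), DMAP (0.1 equiv), CH2Cl2, 0 °C → rt
Reagents that add atoms: none
Why: DMAP-catalysed O-acylation of the secondary benzylic alcohol by the acid chloride, with pyridine as a mild acid scavenger that avoids ketene formation, leaves the carbinol C–O bond and configuration untouched and keeps the E geometry of the tiglate.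

**Step 6**
Reactants: 14 (1R)-1-[(2S,3R)-3-acetoxy-2-(prop-1-en-2-yl)-2,3-dihydro-1-benzofuran-5-yl]ethyl (2E)-2-methylbut-2-enoate
Product: 16 (1R)-1-[(2S,3R)-3-acetoxy-2-(3-oxoprop-1-en-2-yl)-2,3-dihydro-1-benzofuran-5-yl]ethyl (2E)-2-methylbut-2-enoate (CNP0294391.1), via allylic alcohol 15 (not isolated)
Conditions: SeO2 (1.5 equiv), pyridine (1 equiv), 1,4-dioxane (2% H2O), 70 °C, 3 h
Reagents that add atoms: selenium dioxide, O=[Se]=O
Why: Riley allylic oxidation, in which SeO2 attacks the methyl group of the electron-rich 1,1-disubstituted alkene by an ene reaction and 2,3-shift (CH3 is preferred over the ring CH, and the electron-poor tiglate alkene is inert) to give allylic alcohol 15, which is oxidised on to the conjugated aldehyde in the same flask without touching any stereocenter.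

**Compound list**
1 | 4-bromophenol | Oc1ccc(Br)cc1 | starting material
2 | 3-methylbut-2-enal | CC(C)=CC=O | starting material
3 | 6-bromo-4-(2-methylprop-1-en-1-yl)-2-phenyl-4H-1,3,2-benzodioxaborinine (racemic) | CC(C)=CC1OB(c2ccccc2)Oc2ccc(Br)cc12 | intermediate (not isolated)
4 | (6Z)-4-bromo-6-(3-methylbut-2-en-1-ylidene)cyclohexa-2,4-dien-1-one | O=C1C=CC(Br)=C/C1=C/C=C(C)C | intermediate (not isolated)
5 | 6-bromo-2,2-dimethyl-2H-chromene | CC1(C)C=Cc2cc(Br)ccc2O1 | intermediate
6 | N-methoxy-N-methylacetamide | CC(=O)N(C)OC | starting material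
7 | (2,2-dimethyl-2H-chromen-6-yl)lithium | [Li]c1ccc2OC(C)(C)C=Cc2c1 | intermediate (not isolated)
8 | lithium 1-(2,2-dimethyl-2H-chromen-6-yl)-1-[methoxy(methyl)amino]ethan-1-olate (racemic) | CON(C)C(C)(O[Li])c1ccc2OC(C)(C)C=Cc2c1 | intermediate (not isolated)
9 | 1-(2,2-dimethyl-2H-chromen-6-yl)ethan-1-one | CC(=O)c1ccc2OC(C)(C)C=Cc2c1 | intermediate
10 | (3S,4R)-6-acetyl-3-[acetoxy(aryl)-λ3-iodanyl]-2,2-dimethyl-3,4-dihydro-2H-chromen-4-yl acetate, aryl = 2,6-bis[(R)-1-(methoxycarbonyl)ethoxy]phenyl | CC(=O)O[C@@H]1c2cc(C(C)=O)ccc2OC(C)(C)[C@H]1I(OC(C)=O)c1c(O[C@H](C)C(=O)OC)cccc1O[C@H](C)C(=O)OC | intermediate (not isolated)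
11 | (2S,3R)-5-acetyl-2-(prop-1-en-2-yl)-2,3-dihydro-1-benzofuran-3-yl acetate (trans) | C=C(C)[C@@H]1Oc2ccc(C(C)=O)cc2[C@H]1OC(C)=O | intermediate
12 | (2S,3R)-5-[(1R)-1-hydroxyethyl]-2-(prop-1-en-2-yl)-2,3-dihydro-1-benzofuran-3-yl acetate | C=C(C)[C@@H]1Oc2ccc([C@@H](C)O)cc2[C@H]1OC(C)=O | intermediate
13 | (2E)-2-methylbut-2-enoyl chloride (tigloyl chloride) | C/C=C(\C)C(Cl)=O | starting material
14 | (1R)-1-[(2S,3R)-3-acetoxy-2-(prop-1-en-2-yl)-2,3-dihydro-1-benzofuran-5-yl]ethyl (2E)-2-methylbut-2-enoate | C=C(C)[C@@H]1Oc2ccc([C@@H](C)OC(=O)/C(C)=C/C)cc2[C@H]1OC(C)=O | intermediate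
15 | (1R)-1-[(2S,3R)-3-acetoxy-2-(3-hydroxyprop-1-en-2-yl)-2,3-dihydro-1-benzofuran-5-yl]ethyl (2E)-2-methylbut-2-enoate | C=C(CO)[C@@H]1Oc2ccc([C@@H](C)OC(=O)/C(C)=C/C)cc2[C@H]1OC(C)=O | intermediate (not isolated)
16 | (1R)-1-[(2S,3R)-3-acetoxy-2-(3-oxoprop-1-en-2-yl)-2,3-dihydro-1-benzofuran-5-yl]ethyl (2E)-2-methylbut-2-enoate, CNP0294391.1 | C=C(C=O)[C@@H]1Oc2ccc([C@@H](C)OC(=O)/C(C)=C/C)cc2[C@H]1OC(C)=O | target

**Total step count:** 6. **Longest linear sequence:** 6 steps (fully linear, 1 → 5 → 9 → 11 → 12 → 14 → 16).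

**Steps most likely to fail**

Step 3 (the proposed new step). The risks are:
- participation of the C4 acetate from the diaxial conformer of 10 (a dioxolanylium ion, leading to diacetate or to the cis product);
- aryl instead of oxygen migration;
- capture of the tertiary cation by acetate;
- an unproven level and sense of asymmetric induction.

The fallback uses known chemistry, sets out from 9 and comes back at 11. Jacobsen epoxidation of 9 with (S,S)-[N,N'-bis(3,5-di-tert-butylsalicylidene)cyclohexane-1,2-diaminato]manganese chloride (a complex of trivalent manganese; NaOCl, 4-phenylpyridine N-oxide, CH2Cl2, 0 °C) gives (3S,4S)-6-acetyl-3,4-epoxy-2,2-dimethyl-3,4-dihydro-2H-chromene F2. Opening at benzylic C4 with inversion by acetate (CsOAc, AcOH, DMF, 50 °C) gives (3S,4R)-6-acetyl-3-hydroxy-2,2-dimethyl-3,4-dihydro-2H-chromen-4-yl acetate F3. Tf2O with 2,6-di-tert-butyl-4-methylpyridine (CH2Cl2, −78 → 0 °C) gives (3S,4R)-6-acetyl-2,2-dimethyl-3-[(trifluoromethanesulfonyl)oxy]-3,4-dihydro-2H-chromen-4-yl acetate F4. F4 ionises in the flask with anti participation of the ring oxygen (inversion at C3) and loses a methyl proton, giving 11. The acetate-participation risk remains in this fallback; it removes only the asymmetric-induction question and the acetate nucleophile.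

Step 1. The risk is a sluggish ortho-attack of the weakly nucleophilic bromophenol and a low yield. The fallback sets out from 1 and comes back at 5. O-Alkylation of 1 with 3-chloro-3-methylbut-1-yne (CuCl2·2H2O cat., DBU, MeCN, 0 °C) gives 1-bromo-4-[(2-methylbut-3-yn-2-yl)oxy]benzene F1. Heating F1 in N,N-diethylaniline at 190 °C (aryl propargyl ether Claisen rearrangement, 1,5-hydrogen shift, electrocyclization) gives 5.

Step 6. The risks are incomplete or over-oxidation, loss of acetic acid to the aromatic benzofuran, and ionisation of the benzylic tiglate in hot dioxane. The fallback changes the order of events so that the oxidation is done on the robust ketone; it sets out from 11 and comes back at 16.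
- Catalytic SeO2 (0.5 equiv) with t-BuOOH in CH2Cl2 at rt stops at (2S,3R)-5-acetyl-2-(3-hydroxyprop-1-en-2-yl)-2,3-dihydro-1-benzofuran-3-yl acetate F5.
- Transfer hydrogenation as in step 4 gives (2S,3R)-5-[(1R)-1-hydroxyethyl]-2-(3-hydroxyprop-1-en-2-yl)-2,3-dihydro-1-benzofuran-3-yl acetate F6.
- TEMPO (cat.) with PhI(OAc)2 in CH2Cl2 oxidises only the primary allylic alcohol, giving (2S,3R)-5-[(1R)-1-hydroxyethyl]-2-(3-oxoprop-1-en-2-yl)-2,3-dihydro-1-benzofuran-3-yl acetate F7.
- Acylation of F7 with 13 (pyridine, DMAP, CH2Cl2, 0 °C) gives 16.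

**Further compounds**
F1 | step 1 | 1-bromo-4-[(2-methylbut-3-yn-2-yl)oxy]benzene | C#CC(C)(C)Oc1ccc(Br)cc1
F2 | step 3 | (3S,4S)-6-acetyl-3,4-epoxy-2,2-dimethyl-3,4-dihydro-2H-chromene | CC(=O)c1ccc2OC(C)(C)[C@H]3O[C@H]3c2c1
F3 | step 3 | (3S,4R)-6-acetyl-3-hydroxy-2,2-dimethyl-3,4-dihydro-2H-chromen-4-yl acetate | CC(=O)O[C@@H]1c2cc(C(C)=O)ccc2OC(C)(C)[C@H]1O
F4 | step 3 | (3S,4R)-6-acetyl-2,2-dimethyl-3-[(trifluoromethanesulfonyl)oxy]-3,4-dihydro-2H-chromen-4-yl acetate | CC(=O)O[C@@H]1c2cc(C(C)=O)ccc2OC(C)(C)[C@H]1OS(=O)(=O)C(F)(F)F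
F5 | step 6 | (2S,3R)-5-acetyl-2-(3-hydroxyprop-1-en-2-yl)-2,3-dihydro-1-benzofuran-3-yl acetate | C=C(CO)[C@@H]1Oc2ccc(C(C)=O)cc2[C@H]1OC(C)=O
F6 | step 6 | (2S,3R)-5-[(1R)-1-hydroxyethyl]-2-(3-hydroxyprop-1-en-2-yl)-2,3-dihydro-1-benzofuran-3-yl acetate | C=C(CO)[C@@H]1Oc2ccc([C@@H](C)O)cc2[C@H]1OC(C)=O
F7 | step 6 | (2S,3R)-5-[(1R)-1-hydroxyethyl]-2-(3-oxoprop-1-en-2-yl)-2,3-dihydro-1-benzofuran-3-yl acetate | C=C(C=O)[C@@H]1Oc2ccc([C@@H](C)O)cc2[C@H]1OC(C)=O
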